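**Plan**

- Retrosynthesis: the biaryl bond C5–C1' is cut first (Suzuki–Miyaura). The nitrogen ring is then cut at C3–C4 and N–C1 in one retro-[4+2] step, leaving an o-methylaryl methyl ketone and the N-sulfinyl imine of acetaldehyde. The naphthalene is cut to an o-methallylbenzamide.
- Enabling feature: on ring A the acetyl carbon C1 (on C8a) and the methyl carbon C4 (on C4a) are ortho to each other. Light turns this ketone into a hydroxy-o-quinodimethane, a diene C4=C4a–C8a=C1 whose termini are the two atoms that C3=N must bridge.
- Forward order: ring A ketone, then the nitrogen ring by photoenolization/aza-Diels–Alder reaction and acid; separately the second naphthalene ring by anionic annulation, then bromination and borylation; biaryl coupling last.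
- Stereochemistry: C3 (S) is set in the key step by the tert-butanesulfinyl group on the imine nitrogen, which is removed in the same flask.

Key step: step 3

Assumption: the structure defines only C3 (S) and leaves the hindered biaryl axis undefined, so the route fixes C3 and lets the coupling give both axial orientations (separable by chromatography if one is wanted).

**Route**

Step 1
Reactants: 1 1-bromo-2,4-dimethoxy-6-methylbenzene
Product: 2 1-(3-bromo-4,6-dimethoxy-2-methylphenyl)ethan-1-one
Conditions: Ac2O, Bi(OSO2CF3)3 (5 mol%), MeNO2, 50 °C
Reagents that add atoms: acetic anhydride, CC(=O)OC(C)=O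
Why: Friedel–Crafts acylation should go to the free position that is para to one methoxy group and ortho to the other and to the methyl group, the position between the two methoxy groups being the usual minor site of 1,3-dimethoxyarenes; no stereocenter is formed.

Step 2
Reactants: 3 2-methylpropane-2-sulfinamide; 4 acetaldehyde
Product: 5 (E)-N-ethylidene-2-methylpropane-2-sulfinamide
Conditions: MgSO4, PPTS (5 mol%), CH2Cl2, rt (excess 4)
Reagents that add atoms: none
Why: Acid-catalysed condensation of the primary sulfinamide with the aldehyde (imine formation) is driven by the desiccant, gives the E-imine and leaves the sulfur stereocenter untouched.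

Step 3
Reactants: 2 1-(3-bromo-4,6-dimethoxy-2-methylphenyl)ethan-1-one; 5 (E)-N-ethylidene-2-methylpropane-2-sulfinamide
Product: 8 (3S)-5-bromo-6,8-dimethoxy-1,3-dimethyl-3,4-dihydroisoquinoline, via E-dienol 6 (not isolated), via N-sulfinyl hemiaminal cycloadduct 7 (not isolated)
Conditions: hν (365 nm), 5 (3 equiv, its enantiomer chosen for the 3S product), degassed toluene, 15 °C; evaporate; HCl (4 M in dioxane), MeOH, 0 °C to rt; aq. NaHCO3
Reagents that add atoms: none
Why: Proposed new method: excitation of the twisted aryl ketone should trigger 1,5-hydrogen transfer from the ortho methyl group to the carbonyl oxygen and give the E-hydroxy-o-quinodimethane 6, whose CH2 terminus and hydroxylated terminus add across the C=N bond of 5 in a hetero-Diels–Alder reaction (4π + 2π, suprafacial on both partners), after which HCl in methanol cleaves the S–N bond and the hemiaminal loses water to the cyclic imine. The closest known reaction types are the photoenolization/Diels–Alder reaction of o-alkylaryl ketones with electron-poor alkenes, the Mannich-type trapping of photoenols by activated cyclic imines and the acid-promoted formal aza-Diels–Alder reaction of oxygenated dienes with N-sulfinyl imines, while an N-sulfinyl aldimine has not been shown as the partner of a photoenol. The six-membered ring is closed by cycloaddition, the C4–C3 bond forming ahead of the N–C1 bond, and the orientation follows from polarity, since the diene terminus remote from oxygen (C4) is the nucleophilic one and attacks the imine carbon. The new stereocenter C3 is controlled by the sulfur stereocenter of the auxiliary: a hydrogen bond from the dienol OH to the sulfinyl oxygen should hold the S=O group on the diene side and the tert-butyl group away, so that the diene adds to one face, as in chelate-controlled additions of carbon nucleophiles to sulfinyl aldimines, and gives 3S from the appropriate sulfinyl imine enantiomer. The step needs site selectivity in the hydrogen transfer, which is secured because the ortho methyl group is the only C–H donor within reach of the carbonyl oxygen (the other ortho position carries OMe), and untrapped dienol returns to ketone 2 by a 1,5-hydrogen shift without loss. It also needs the C–Br bond to survive, which the low triplet energy of the dimethoxyaryl ketone should allow, and it is run before the naphthalene is attached so that no low-lying naphthalene triplet can quench the excited ketone.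

Step 4
Reactants: 9 N,N-diethyl-2-methoxybenzamide
Product: 12 N,N-diethyl-2-methoxy-6-(2-methylprop-2-en-1-yl)benzamide, via aryllithium 10 (not isolated), via arylmagnesium bromide 11 (not isolated)
Conditions: s-BuLi, TMEDA, THF, −78 °C; MgBr2·OEt2; CH2=C(CH3)CH2Br, −78 °C to rt
Reagents that add atoms: 3-bromo-2-methylprop-1-ene, C=C(C)CBr
Why: Directed ortho-metalation should place lithium next to the tertiary amide, the stronger directing group, and transmetalation to magnesium lets the aryl nucleophile undergo clean allylic substitution on the methallyl bromide.

Step 5
Reactants: 12 N,N-diethyl-2-methoxy-6-(2-methylprop-2-en-1-yl)benzamide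
Product: 13 8-methoxy-3-methylnaphthalen-1-ol
Conditions: LDA (2.2 equiv), THF, −78 °C to rt; aq. HCl
Reagents that add atoms: none
Why: Anionic ring annulation of an o-allylbenzamide: deprotonation of the benzylic, allylic CH2 gives a delocalized anion whose terminal carbon attacks the amide carbonyl, and loss of diethylamide followed by tautomerization gives the naphthol with the methoxy group peri to the hydroxyl group.

Step 6
Reactants: 13 8-methoxy-3-methylnaphthalen-1-ol
Product: 14 1,8-dimethoxy-3-methylnaphthalene
Conditions: MeI, K2CO3, DMF, rt
Reagents that add atoms: iodomethane, CI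
Why: Williamson ether synthesis on the naphthoxide is a routine O-methylation.

Step 7
Reactants: 14 1,8-dimethoxy-3-methylnaphthalene
Product: 15 1-bromo-4,5-dimethoxy-2-methylnaphthalene
Conditions: NBS, MeCN, 0 °C to rt
Reagents that add atoms: N-bromosuccinimide, O=C1CCC(=O)N1Br
Why: Electrophilic aromatic bromination should enter para to a methoxy group on the more electron-rich, methyl-bearing ring, at the position that is also ortho to the methyl group.

Step 8
Reactants: 15 1-bromo-4,5-dimethoxy-2-methylnaphthalene
Product: 17 (4,5-dimethoxy-2-methylnaphthalen-1-yl)boronic acid, via naphthyllithium 16 (not isolated)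
Conditions: n-BuLi, THF, −78 °C; B(OMe)3, −78 °C to rt; aq. HCl
Reagents that add atoms: trimethyl borate, COB(OC)OC; water, O
Why: Bromine–lithium exchange followed by trapping with the borate and hydrolysis is the standard route to hindered arylboronic acids.

Step 9
Reactants: 8 (3S)-5-bromo-6,8-dimethoxy-1,3-dimethyl-3,4-dihydroisoquinoline; 17 (4,5-dimethoxy-2-methylnaphthalen-1-yl)boronic acid
Product: 18 O-methylancistrocladinine
Conditions: Pd(OAc)2 (5 mol%), SPhos (10 mol%), K3PO4, toluene/H2O, 100 °C
Reagents that add atoms: none
Why: Suzuki–Miyaura coupling with a bulky dialkylbiarylphosphine ligand is the established way to tetra-ortho-substituted biaryls of this alkaloid class; the hindered cyclic imine and the non-acidic C3 stereocenter should pass unchanged, and both axial orientations are expected.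

**Compound list**

1 | 1-bromo-2,4-dimethoxy-6-methylbenzene (2-bromo-3,5-dimethoxytoluene) | Cc1cc(OC)cc(OC)c1Br | starting material
2 | 1-(3-bromo-4,6-dimethoxy-2-methylphenyl)ethan-1-one | CC(=O)c1c(C)c(Br)c(OC)cc1OC | intermediate
3 | 2-methylpropane-2-sulfinamide (one enantiomer; hand of the sulfinyl group not drawn here or in 5, 7 and F3) | CC(C)(C)S(=O)N | starting material
4 | acetaldehyde | CC=O | starting material
5 | (E)-N-ethylidene-2-methylpropane-2-sulfinamide | CC(C)(C)S(=O)/N=C/C | intermediate
6 | (Z)-1-(3-bromo-4,6-dimethoxy-2-methylidenecyclohexa-3,5-dien-1-ylidene)ethan-1-ol (E-dienol, OH turned away from the CH2 terminus) | O/C(C)=C1/C(=C)C(Br)=C(OC)C=C1OC | intermediate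
7 | (3S)-5-bromo-2-(tert-butylsulfinyl)-6,8-dimethoxy-1,3-dimethyl-1,2,3,4-tetrahydroisoquinolin-1-ol (C1 of either configuration) | C[C@H]1Cc2c(Br)c(OC)cc(OC)c2C(C)(O)N1S(=O)C(C)(C)C | intermediate
8 | (3S)-5-bromo-6,8-dimethoxy-1,3-dimethyl-3,4-dihydroisoquinoline | COc1cc(OC)c(Br)c2c1C(C)=N[C@@H](C)C2 | intermediate
9 | N,N-diethyl-2-methoxybenzamide | CCN(CC)C(=O)c1ccccc1OC | starting material
10 | [2-(diethylcarbamoyl)-3-methoxyphenyl]lithium | CCN(CC)C(=O)c1c([Li])cccc1OC | intermediate
11 | [2-(diethylcarbamoyl)-3-methoxyphenyl]magnesium bromide | CCN(CC)C(=O)c1c([Mg]Br)cccc1OC | intermediate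
12 | N,N-diethyl-2-methoxy-6-(2-methylprop-2-en-1-yl)benzamide | CCN(CC)C(=O)c1c(CC(C)=C)cccc1OC | intermediate
13 | 8-methoxy-3-methylnaphthalen-1-ol | COc1cccc2cc(C)cc(O)c12 | intermediate
14 | 1,8-dimethoxy-3-methylnaphthalene | COc1cccc2cc(C)cc(OC)c12 | intermediate
15 | 1-bromo-4,5-dimethoxy-2-methylnaphthalene | COc1cc(C)c(Br)c2cccc(OC)c12 | intermediate
16 | (4,5-dimethoxy-2-methylnaphthalen-1-yl)lithium | COc1cc(C)c([Li])c2cccc(OC)c12 | intermediate
17 | (4,5-dimethoxy-2-methylnaphthalen-1-yl)boronic acid | COc1cc(C)c(B(O)O)c2cccc(OC)c12 | intermediate
18 | O-methylancistrocladinine, (3S)-5-(4,5-dimethoxy-2-methylnaphthalen-1-yl)-6,8-dimethoxy-1,3-dimethyl-3,4-dihydroisoquinoline | COc1cc(OC)c(-c2c(C)cc(OC)c3c(OC)cccc23)c2c1C(C)=N[C@@H](C)C2 | target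

**Count and risks**

Total step count: 9. Longest linear sequence: 6 steps (steps 4 to 9, from amide 9).

Steps most likely to fail:

1. Step 3 (proposed new method). The short-lived dienol may return to the ketone faster than the weakly dienophilic imine traps it, the sulfinyl imine may degrade under irradiation, and the facial selectivity may be poor if the hydrogen-bonded arrangement does not hold. Fallback by known chemistry, lateral metalation in place of photoenolization; it sets out from 1 and comes back to the route at 8. Electrophilic cyanation of 1 (ClSO2NCO, MeCN, then DMF) at the same ring position should give 3-bromo-4,6-dimethoxy-2-methylbenzonitrile F1. LDA in THF at −78 °C deprotonates the ortho methyl group, the nitrile having no α-hydrogen of its own, to give [(2-bromo-6-cyano-3,5-dimethoxyphenyl)methyl]lithium F2. F2 adds to the appropriate enantiomer of imine 5 under chelate control to give N-[(2S)-1-(2-bromo-6-cyano-3,5-dimethoxyphenyl)propan-2-yl]-2-methylpropane-2-sulfinamide F3. Methyllithium (THF, −78 °C, where bromine–lithium exchange is slow) then adds to the nitrile, and HCl in methanol removes the sulfinyl group; the free amine closes onto the ketimine carbon with loss of ammonia to give 8. In this fallback the C3–C4 bond is made between two molecules and the ring closes at nitrogen.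

2. Step 9. Transmetalation and reductive elimination at the tetra-ortho-substituted axis may be slow, so that protodeboronation of the electron-rich boronic acid and binding of the imine nitrogen to palladium take over. Fallback with a zinc nucleophile made directly from the bromide, which removes the protodeboronation channel and bypasses step 8; it sets out from 15 (with 8) and comes back at 18. Bromine–lithium exchange of 15 gives naphthyllithium 16, and ZnCl2 converts it into (4,5-dimethoxy-2-methylnaphthalen-1-yl)zinc chloride F4. F4 is coupled with 8 in a Negishi reaction (Pd2(dba)3, RuPhos, THF, 70 °C).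

3. Step 7. Bromination may go to the para position of the other ring, or go on to a dibromide. Fallback that changes the order so that a free hydroxyl group, the stronger para director, fixes the site; it sets out from 13 and comes back at 15. Naphthol 13 is brominated (NBS, MeCN, −20 °C) to 4-bromo-8-methoxy-3-methylnaphthalen-1-ol F5, which is then O-methylated (MeI, K2CO3, DMF) to 15.

**Further compounds**

F1 | step 3 | 3-bromo-4,6-dimethoxy-2-methylbenzonitrile | N#Cc1c(C)c(Br)c(OC)cc1OC
F2 | step 3 | [(2-bromo-6-cyano-3,5-dimethoxyphenyl)methyl]lithium | [Li]Cc1c(Br)c(OC)cc(OC)c1C#N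
F3 | step 3 | N-[(2S)-1-(2-bromo-6-cyano-3,5-dimethoxyphenyl)propan-2-yl]-2-methylpropane-2-sulfinamide | C[C@@H](Cc1c(Br)c(OC)cc(OC)c1C#N)NS(=O)C(C)(C)C
F4 | step 9 | (4,5-dimethoxy-2-methylnaphthalen-1-yl)zinc chloride | COc1cc(C)c([Zn]Cl)c2cccc(OC)c12
F5 | step 7 | 4-bromo-8-methoxy-3-methylnaphthalen-1-ol | COc1cccc2c(Br)c(C)cc(O)c12
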